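**Retrosynthetic overview**

1. Feature: unit 2 is the genistein joined through C8. Its ring A is a phloroglucinol in which the aryl-bearing C8 sits between the oxygenated carbons C7 and C8a, and the third oxygen (C5–O) is para to C8. A vinylketene/ynol ether benzannulation delivers exactly this 2-aryl-1,3,5-trioxygenated arene.
2. Endgame: five O-alkyl groups are stripped. Both rings C are then opened together (C2 comes from DMF) and both C4–C4a bonds are cut (twofold acylation with 4-methoxyphenylacetic acid). This leads back to a biaryl triol in which each ring has two equivalent CH positions and the C5 oxygens of both units are alkylated, so they cannot close ring C.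
3. Key disconnection: ring A of unit 2 (C8–C8a and C6–C7 new, C4a–C8a broken and re-made) goes back to 3-ethoxycyclobutenone and the triisopropylsilyl ynol ether that carries ring A of unit 1.
4. Precursors: the siloxyalkyne comes in three steps from 4-hydroxy-2,6-dimethoxybenzaldehyde (benzylation, one-carbon homologation, acetylide oxidation with silylation). The cyclobutenone comes in one step from ethoxyacetylene and ketene made from acetyl chloride.
5. Ring order: ring A of unit 1 and both rings B are bought. The cyclobutenone is made next, then ring A of unit 2, then both rings C in one operation.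

Key step: step 5

Assumption: the SMILES defines no configuration for the biaryl axis between C6 of unit 1 and C8 of unit 2, so the axis is left uncontrolled and the target is made as the racemate.

**Step 1**
Reactants: 1 4-hydroxy-2,6-dimethoxybenzaldehyde
Product: 2 4-(benzyloxy)-2,6-dimethoxybenzaldehyde
Conditions: BnBr, K2CO3, DMF, rt to 50 °C
Reagents that add atoms: benzyl bromide, BrCc1ccccc1
Why: Williamson ether synthesis on the acidic para-formyl phenol, which puts a base- and organolithium-stable mark on the oxygen that will become O1 of unit 1.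

**Step 2**
Reactants: 2 4-(benzyloxy)-2,6-dimethoxybenzaldehyde
Product: 3 5-(benzyloxy)-2-ethynyl-1,3-dimethoxybenzene
Conditions: MeCOC(N2)P(O)(OMe)2, K2CO3, MeOH–THF, rt
Reagents that add atoms: dimethyl (1-diazo-2-oxopropyl)phosphonate, CC(=O)C(=[N+]=[N-])P(=O)(OC)OC
Why: Seyferth–Gilbert homologation in its Ohira–Bestmann form converts a non-enolisable aryl aldehyde into the terminal alkyne in one mild, weakly basic operation that touches none of the three ethers.

**Step 3**
Reactants: 3 5-(benzyloxy)-2-ethynyl-1,3-dimethoxybenzene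
Product: 6 {[4-(benzyloxy)-2,6-dimethoxyphenyl]ethynyl}oxy(triisopropyl)silane, via lithium acetylide 4 (not isolated), via lithium ynolate 5 (not isolated)
Conditions: n-BuLi, THF, −78 °C; t-BuOOLi (from anhydrous t-BuOOH and LiN(SiMe3)2), THF, −78 to 0 °C; i-Pr3SiOTf, −78 to 0 °C
Reagents that add atoms: tert-butyl hydroperoxide, CC(C)(C)OO; triisopropylsilyl trifluoromethanesulfonate, CC(C)[Si](C(C)C)(C(C)C)OS(=O)(=O)C(F)(F)F
Why: The acetylide carbon of 4 attacks the peroxide oxygen of t-BuOOLi with loss of t-BuOLi (known oxidation of lithium acetylides to ynolates), and the bulky silyl triflate then traps ynolate 5 on oxygen rather than on the aryl-shielded carbon, giving a chromatographable silyl ynol ether.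

**Step 4**
Reactants: 7 ethoxyacetylene; 8 acetyl chloride
Product: 10 3-ethoxycyclobut-2-en-1-one, via ketene 9 (not isolated)
Conditions: Et3N, Et2O, 8 added slowly to excess 7, 0 °C to rt
Reagents that add atoms: none
Why: Dehydrochlorination of 8 gives ketene 9, which is caught as it forms by the electron-rich ynol ether in a regioselective [2+2] cycloaddition (CH terminus of 7 to the ketene carbonyl carbon), while slow addition and an excess of cheap 7 hold back ketene oligomerisation.

**Step 5**
Reactants: 6 {[4-(benzyloxy)-2,6-dimethoxyphenyl]ethynyl}oxy(triisopropyl)silane; 10 3-ethoxycyclobut-2-en-1-one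
Product: 15 2-[4-(benzyloxy)-2,6-dimethoxyphenyl]-5-ethoxy-3-[(triisopropylsilyl)oxy]phenol, via vinylketene 11 (not isolated), via vinylcyclobutenone 12 (not isolated), via dienylketene 13 (not isolated), via cyclohexadienone 14 (not isolated)
Conditions: degassed toluene, sealed vessel, 80 then 110 °C, 10 (1.3 equiv) added in portions
Reagents that add atoms: none
Why: This is a Danheiser benzannulation, the known thermal cascade of a cyclobutenone with a triisopropylsiloxyalkyne: 4π electrocyclic opening of 10 breaks C4a–C8a and gives vinylketene 11, whose ketene carbon (future C8a) takes the nucleophilic aryl-bearing alkyne carbon (C8) in a [2+2] addition that also joins the siloxy carbon (C7) to C6 and gives 12. A second, reversible 4π opening of 12 breaks the old C8a–C6 bond to give dienylketene 13, and ring A of unit 2 closes by 6π electrocyclisation of 13 that re-forms C4a–C8a (14), after which enolisation gives the phenol. No stereocentre survives (the one in 12 is destroyed on opening), and the new biaryl axis is not yet stereogenic because the dimethoxyaryl ring is symmetric. The selectivity needed is the orientation of the [2+2] step, and it is secured by the polarisation of 6: donation from the siloxy oxygen makes the aryl-bearing carbon the nucleophile while the ketene carbonyl carbon is the only strong electrophile, so the aryl group must end between C7–O and C8a–O and the ethoxy group para to it at C5. The ketene oxygen emerges as the one free hydroxyl next to the aryl group, the bulky silyl group slows O-to-C silyl migration in 6 at the reaction temperature, and portionwise addition of 10 keeps the vinylketene from consuming itself or esterifying the hindered phenol.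

**Step 6**
Reactants: 15 2-[4-(benzyloxy)-2,6-dimethoxyphenyl]-5-ethoxy-3-[(triisopropylsilyl)oxy]phenol
Product: 16 2-[4-(benzyloxy)-2,6-dimethoxyphenyl]-5-ethoxybenzene-1,3-diol
Conditions: Bu4NF, AcOH, THF, 0 °C
Reagents that add atoms: none
Why: Fluoride-induced cleavage of the aryl silyl ether under acetic acid buffering leaves the alkyl ethers alone, and with both flanking oxygens free ring A of unit 2 becomes symmetric about its C5–C8 line, so that C4a and C6 are equivalent and the coming acylation has no regiochemical choice.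

**Step 7**
Reactants: 16 2-[4-(benzyloxy)-2,6-dimethoxyphenyl]-5-ethoxybenzene-1,3-diol
Product: 17 5-ethoxy-2-(4-hydroxy-2,6-dimethoxyphenyl)benzene-1,3-diol
Conditions: H2 (1 atm), 10% Pd/C, EtOAc–EtOH, rt
Reagents that add atoms: none
Why: Catalytic hydrogenolysis of the benzyl aryl ether frees the future O1 of unit 1, and it is placed before any chromenone C2=C3 bond exists so that nothing else can be reduced.

**Step 8**
Reactants: 17 5-ethoxy-2-(4-hydroxy-2,6-dimethoxyphenyl)benzene-1,3-diol; 18 4-methoxyphenylacetic acid (2.3 equiv)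
Product: 19 1-(6-ethoxy-2,4-dihydroxy-3-{4-hydroxy-2,6-dimethoxy-3-[(4-methoxyphenyl)acetyl]phenyl}phenyl)-2-(4-methoxyphenyl)ethan-1-one (bis-deoxybenzoin)
Conditions: BF3·OEt2 (neat), argon, 80–85 °C; aq NaOAc
Reagents that add atoms: none
Why: Twofold Friedel–Crafts acylation of phenols by an arylacetic acid in BF3·OEt2 (the standard deoxybenzoin synthesis): each ring offers only two equivalent CH positions ortho to a free hydroxyl, boron chelation of each new ortho-hydroxyketone damps that ring against a second acylation, and BF3 leaves the C5 ethers in place, so a single constitutional isomer should form (the axis becomes stereogenic here and is formed racemic).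

**Step 9**
Reactants: 19 bis-deoxybenzoin
Product: 21 5-ethoxy-7-hydroxy-8-[5,7-dimethoxy-3-(4-methoxyphenyl)-4-oxo-4H-chromen-6-yl]-3-(4-methoxyphenyl)-4H-chromen-4-one, via bis(enaminone) 20 (not isolated)
Conditions: BF3·OEt2, DMF, 10 °C; MeSO2Cl, DMF, 50 to 90 °C; H2O
Reagents that add atoms: N,N-dimethylformamide, CN(C)C=O
Why: Vilsmeier-type formylation of both activated methylene groups gives 20, and each ring C then closes by addition–elimination of the only hydroxyl ortho to its ketone (C8a–OH, since C5–O is still alkylated) with loss of dimethylamine, a standard isoflavone closure that tolerates the free 7-hydroxyl of unit 2.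

**Step 10**
Reactants: 21 5-ethoxy-7-hydroxy-8-[5,7-dimethoxy-3-(4-methoxyphenyl)-4-oxo-4H-chromen-6-yl]-3-(4-methoxyphenyl)-4H-chromen-4-one
Product: 22 6-[5,7-dihydroxy-3-(4-hydroxyphenyl)-4-oxo-4H-chromen-8-yl]-5,7-dihydroxy-3-(4-hydroxyphenyl)-4H-chromen-4-one (CNP0184660.0)
Conditions: BBr3 (large excess), CH2Cl2, −78 °C to rt; ice-water
Reagents that add atoms: none
Why: Lewis acid ether cleavage with BBr3 removes the two chelation-activated C5 ethers first and then the 7-methoxy and both ring B methoxy groups, and its low temperature avoids the Wessely–Moser ring opening and reclosure that hot protic acids could cause once the 5-hydroxyls are free.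

**Compound list**

1 | 4-hydroxy-2,6-dimethoxybenzaldehyde | O=Cc1c(OC)cc(O)cc1OC | starting material
2 | 4-(benzyloxy)-2,6-dimethoxybenzaldehyde | O=Cc1c(OC)cc(OCc2ccccc2)cc1OC | intermediate
3 | 5-(benzyloxy)-2-ethynyl-1,3-dimethoxybenzene | C#Cc1c(OC)cc(OCc2ccccc2)cc1OC | intermediate
4 | lithium [4-(benzyloxy)-2,6-dimethoxyphenyl]acetylide | [Li+].[C-]#Cc1c(OC)cc(OCc2ccccc2)cc1OC | intermediate
5 | lithium 2-[4-(benzyloxy)-2,6-dimethoxyphenyl]ethynolate | [Li+].[O-]C#Cc1c(OC)cc(OCc2ccccc2)cc1OC | intermediate
6 | {[4-(benzyloxy)-2,6-dimethoxyphenyl]ethynyl}oxy(triisopropyl)silane | CC(C)[Si](OC#Cc1c(OC)cc(OCc2ccccc2)cc1OC)(C(C)C)C(C)C | intermediate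
7 | ethoxyacetylene | C#COCC | starting material
8 | acetyl chloride | CC(=O)Cl | starting material
9 | ketene | C=C=O | intermediate
10 | 3-ethoxycyclobut-2-en-1-one | CCOC1=CC(=O)C1 | intermediate
11 | 3-ethoxybuta-1,3-dien-1-one (vinylketene) | C=C(OCC)C=C=O | intermediate
12 | 2-[4-(benzyloxy)-2,6-dimethoxyphenyl]-4-(1-ethoxyethenyl)-3-[(triisopropylsilyl)oxy]cyclobut-2-en-1-one (racemic) | O=C1C(c2c(OC)cc(OCc3ccccc3)cc2OC)=C(O[Si](C(C)C)(C(C)C)C(C)C)C1C(=C)OCC | intermediate
13 | 2-[4-(benzyloxy)-2,6-dimethoxyphenyl]-5-ethoxy-3-[(triisopropylsilyl)oxy]hexa-1,3,5-trien-1-one (dienylketene, ketenyl and ethoxyvinyl groups cis on the central double bond) | O=C=C(c1c(OC)cc(OCc2ccccc2)cc1OC)/C(O[Si](C(C)C)(C(C)C)C(C)C)=C\C(=C)OCC | intermediate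
14 | 2-[4-(benzyloxy)-2,6-dimethoxyphenyl]-5-ethoxy-3-[(triisopropylsilyl)oxy]cyclohexa-2,4-dien-1-one | O=C1CC(OCC)=CC(O[Si](C(C)C)(C(C)C)C(C)C)=C1c1c(OC)cc(OCc2ccccc2)cc1OC | intermediate
15 | 2-[4-(benzyloxy)-2,6-dimethoxyphenyl]-5-ethoxy-3-[(triisopropylsilyl)oxy]phenol | Oc1cc(OCC)cc(O[Si](C(C)C)(C(C)C)C(C)C)c1-c1c(OC)cc(OCc2ccccc2)cc1OC | intermediate
16 | 2-[4-(benzyloxy)-2,6-dimethoxyphenyl]-5-ethoxybenzene-1,3-diol | Oc1cc(OCC)cc(O)c1-c1c(OC)cc(OCc2ccccc2)cc1OC | intermediate
17 | 5-ethoxy-2-(4-hydroxy-2,6-dimethoxyphenyl)benzene-1,3-diol | Oc1cc(OCC)cc(O)c1-c1c(OC)cc(O)cc1OC | intermediate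
18 | 4-methoxyphenylacetic acid | COc1ccc(CC(=O)O)cc1 | starting material
19 | 1-(6-ethoxy-2,4-dihydroxy-3-{4-hydroxy-2,6-dimethoxy-3-[(4-methoxyphenyl)acetyl]phenyl}phenyl)-2-(4-methoxyphenyl)ethan-1-one (bis-deoxybenzoin, racemic axis) | O=C(Cc1ccc(OC)cc1)c1c(OCC)cc(O)c(-c2c(OC)cc(O)c(C(=O)Cc3ccc(OC)cc3)c2OC)c1O | intermediate
20 | bis(enaminone): 19 with a dimethylaminomethylidene group on each of its two CH2 carbons | CN(C)C=C(C(=O)c1c(OCC)cc(O)c(-c2c(OC)cc(O)c(C(=O)C(=CN(C)C)c3ccc(OC)cc3)c2OC)c1O)c1ccc(OC)cc1 | intermediate
21 | 5-ethoxy-7-hydroxy-8-[5,7-dimethoxy-3-(4-methoxyphenyl)-4-oxo-4H-chromen-6-yl]-3-(4-methoxyphenyl)-4H-chromen-4-one | O=c1c(-c2ccc(OC)cc2)coc2c(-c3c(OC)cc4occ(-c5ccc(OC)cc5)c(=O)c4c3OC)c(O)cc(OCC)c12 | intermediate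
22 | 6-[5,7-dihydroxy-3-(4-hydroxyphenyl)-4-oxo-4H-chromen-8-yl]-5,7-dihydroxy-3-(4-hydroxyphenyl)-4H-chromen-4-one | O=c1c(-c2ccc(O)cc2)coc2cc(O)c(-c3c(O)cc(O)c4c(=O)c(-c5ccc(O)cc5)coc34)c(O)c12 | target

**Step count**

- Total step count: 10
- Longest linear sequence: 9 (steps 1, 2, 3, 5, 6, 7, 8, 9, 10)

**Steps most likely to fail**

Step 5. Two things may go wrong.
- The vinylogous-ester stabilisation of 10 may push its ring opening to temperatures at which 6 is lost through O-to-C silyl migration and oligomerisation.
- The two ortho-methoxy groups may slow the [2+2] capture, so that the vinylketene reacts with itself.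

The fallback makes the same vinylketene at room temperature by a photochemical Wolff rearrangement, the diazoketone version of the benzannulation. It sets out from 6. Ethyl vinyl ether is lithiated with t-BuLi and acylated with N-methoxy-N-methylacetamide to give 3-ethoxybut-3-en-2-one F1. Its lithium enolate (LiN(SiMe3)2, THF, −78 °C) is trifluoroacetylated with CF3CO2CH2CF3 to give crude 5-ethoxy-1,1,1-trifluorohex-5-ene-2,4-dione F2. Detrifluoroacetylative diazo transfer (MeSO2N3, Et3N, H2O, MeCN) then gives 1-diazo-3-ethoxybut-3-en-2-one F3. Irradiation of F3 with 6 in CH2Cl2 at rt should pass through 11 to 12. Brief warming in toluene takes 12 through 13 and 14, and the route is rejoined at 15.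

Step 8. Hot BF3·OEt2 may cause any of four problems.
- It may stop after one acylation.
- It may acylate one ring twice.
- It may cleave an alkyl ether next to a new ketone, which would later let ring C close the wrong way.
- It may let a hydroxyl ortho to the axis attack a methoxy-bearing carbon of the other ring with loss of methanol, closing a dibenzofuran.

The fallback replaces the acylium chemistry by a twofold Houben–Hoesch reaction at low temperature. It sets out from 17. Treatment with 4-methoxyphenylacetonitrile, ZnCl2 and dry HCl in Et2O at 0 °C should precipitate the bis(ketiminium chloride) F4, which is thereby withdrawn from further reaction. Hydrolysis of F4 in warm water comes back to the route at 19.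

Step 10. Partly dealkylated boron aryloxides may precipitate from CH2Cl2 before the three unactivated ethers are cleaved. These are the 7-methoxy group of unit 1 and the two ring B methoxy groups. Forcing the reaction invites opening and reclosure of ring C. The fallback removes the ring B protecting groups from the plan. It sets out from 17. Acylation with unprotected 4-hydroxyphenylacetic acid in BF3·OEt2 gives the ring B unprotected bis-deoxybenzoin F5. Treatment with DMF, MeSO2Cl and BF3·OEt2 as in step 9 passes through the ring B unprotected bis(enaminone) F6 to the tri-O-alkyl bis-isoflavone F7. F7 holds only three ethers, two of them chelation-activated at C5, so BBr3 has one unactivated ether left to cleave, and the route is rejoined at 22.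

**Further compounds**

F1 | step 5 | 3-ethoxybut-3-en-2-one | C=C(OCC)C(C)=O
F2 | step 5 | 5-ethoxy-1,1,1-trifluorohex-5-ene-2,4-dione | C=C(OCC)C(=O)CC(=O)C(F)(F)F
F3 | step 5 | 1-diazo-3-ethoxybut-3-en-2-one | C=C(OCC)C(=O)C=[N+]=[N-]
F4 | step 8 | bis(ketiminium chloride), the dihydrochloride of the diimine of 19 | N=C(Cc1ccc(OC)cc1)c1c(OCC)cc(O)c(-c2c(OC)cc(O)c(C(=N)Cc3ccc(OC)cc3)c2OC)c1O.Cl.Cl
F5 | step 10 | ring B unprotected bis-deoxybenzoin, 1-(6-ethoxy-2,4-dihydroxy-3-{4-hydroxy-3-[(4-hydroxyphenyl)acetyl]-2,6-dimethoxyphenyl}phenyl)-2-(4-hydroxyphenyl)ethan-1-one | O=C(Cc1ccc(O)cc1)c1c(OCC)cc(O)c(-c2c(OC)cc(O)c(C(=O)Cc3ccc(O)cc3)c2OC)c1O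
F6 | step 10 | ring B unprotected bis(enaminone), F5 with a dimethylaminomethylidene group on each CH2 carbon | CN(C)C=C(C(=O)c1c(OCC)cc(O)c(-c2c(OC)cc(O)c(C(=O)C(=CN(C)C)c3ccc(O)cc3)c2OC)c1O)c1ccc(O)cc1
F7 | step 10 | tri-O-alkyl bis-isoflavone, 5-ethoxy-7-hydroxy-3-(4-hydroxyphenyl)-8-[3-(4-hydroxyphenyl)-5,7-dimethoxy-4-oxo-4H-chromen-6-yl]-4H-chromen-4-one | O=c1c(-c2ccc(O)cc2)coc2c(-c3c(OC)cc4occ(-c5ccc(O)cc5)c(=O)c4c3OC)c(O)cc(OCC)c12
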